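The target is a saturated, unbranched C20 acyl chain on a benzyl ester; it has no stereocentre, no C=C bond, and the phenyl ring is its only ring.
First cut: the C3–C4 bond, which lies between two CH2 groups. C4–C20 becomes a heptadecyl unit and C1–C3 a CH2CH2C(=O)OCH2Ph unit; both carbons of this bond are primary and the ester carbonyl C1 sits two atoms from C3, so each unit can be carried by a carboxylic acid that gives up CO2.
Second cut: the C1(=O)–OCH2Ph bond of the ester, which leads back to succinic anhydride 1 and benzyl alcohol 2.
Forward: 1 and 2 give half-ester 3; N-hydroxyphthalimide 4 converts 3 into redox-active ester 5 and stearic acid 6 into redox-active ester 7; 5 and 7 are joined, with loss of two CO2, to the target 8. The chain is completed last, by one C(sp3)–C(sp3) bond between a C3 and a C17 fragment, with the benzyl ester already in place.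
Stereochemistry: nothing has to be set or protected, and no ring is formed at any stage.

Key step: step 4

Step 1
Reactants: 1 succinic anhydride; 2 benzyl alcohol
Product: 3 4-(benzyloxy)-4-oxobutanoic acid (monobenzyl succinate)
Conditions: 1 (1.1 equiv), 2 (1.0 equiv), 4-(dimethylamino)pyridine (DMAP, 0.1 equiv), toluene, 80 °C
Reagents that add atoms: none
Why: DMAP-catalysed alcoholysis of a cyclic anhydride: the primary alcohol opens the five-membered ring once by acyl transfer, the carboxylic acid released cannot be esterified again without an activating agent so the reaction should stop at the half-ester, every atom of 1 and 2 is kept in 3, and 3 should be separable from neutral material by extraction into aqueous bicarbonate and re-acidification.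

Step 2
Reactants: 3 4-(benzyloxy)-4-oxobutanoic acid; 4 N-hydroxyphthalimide
Product: 5 benzyl 1,3-dioxoisoindolin-2-yl butanedioate (the N-acyloxyphthalimide of 3)
Conditions: 4 (1.05 equiv), N,N'-diisopropylcarbodiimide (DIC, 1.1 equiv), DMAP (0.1 equiv), CH2Cl2, 0 °C to rt
Reagents that add atoms: none
Why: Steglich-type carbodiimide esterification: the carbodiimide activates the free acid, DMAP passes the acyl group to the N–OH oxygen of 4, the water formally lost ends in the urea of the carbodiimide, and the benzyl ester at the other chain end should not be touched under these neutral conditions.

Step 3
Reactants: 6 stearic acid (octadecanoic acid); 4 N-hydroxyphthalimide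
Product: 7 1,3-dioxoisoindolin-2-yl octadecanoate (the N-acyloxyphthalimide of stearic acid)
Conditions: 4 (1.05 equiv), DIC (1.1 equiv), DMAP (0.1 equiv), CH2Cl2/THF (4:1), rt
Reagents that add atoms: none
Why: The same Steglich-type carbodiimide esterification on an unhindered fatty acid with no other functional group, the THF cosolvent keeping the C18 acid in solution, and the product is expected to be a crystalline solid that can be freed from the urea by recrystallisation.

Step 4
Reactants: 5 benzyl 1,3-dioxoisoindolin-2-yl butanedioate; 7 1,3-dioxoisoindolin-2-yl octadecanoate
Product: 8 benzyl eicosanoate (eicosanoic acid phenylmethyl ester)
Conditions: 7 (1.0 equiv), 5 (3.0 equiv), NiCl2·6H2O (20 mol%), 2,2':6',2''-terpyridine (20 mol%), AgNO3 (0.3 equiv, plates silver nanoparticles onto the cathode), LiCl (supporting electrolyte), DMF/THF (1:1), Mg anode, reticulated vitreous carbon cathode, undivided cell, constant current, rt; aq. HCl work-up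
Reagents that add atoms: none
Why: Cathodic reduction, relayed by low-valent nickel bearing the terpyridine ligand, puts one electron into each N-acyloxyphthalimide, which then loses phthalimide anion and CO2 to give the primary heptadecyl radical from 7 and the primary 2-(benzyloxycarbonyl)ethyl radical from 5; nickel takes up the two alkyl groups in turn and reductive elimination from the dialkylnickel species forms the C3–C4 bond of the eicosanoate chain, while the dissolving Mg anode balances the charge as magnesium ions. The closest known reaction type is the nickel-electrocatalytic doubly decarboxylative C(sp3)–C(sp3) cross-coupling of two redox-active esters, the reductive counterpart of a mixed Kolbe electrolysis, for which two unhindered primary partners are the most favourable case. No ring closes and no stereocentre is created, so neither a mode of cyclisation nor a controlling element is involved. The only selectivity required is cross- over homo-coupling; it is close to statistical and is secured by the threefold excess of the cheap succinate ester 5, so that the limiting stearate ester 7 should end mainly in 8, while the surplus of 5 ends as polar dibenzyl adipate, which chromatography or crystallisation should remove together with traces of tetratriacontane. The benzyl ester lies outside the potential window of the nickel-mediated reduction and meets no base, alcohol solvent, hydrogen or anodic oxidation, the anode reaction being magnesium dissolution, so it should pass unchanged.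

Compound list
1 | succinic anhydride | O=C1CCC(=O)O1 | starting material
2 | benzyl alcohol | OCc1ccccc1 | starting material
3 | 4-(benzyloxy)-4-oxobutanoic acid (monobenzyl succinate) | OC(=O)CCC(=O)OCc1ccccc1 | intermediate
4 | N-hydroxyphthalimide | ON1C(=O)c2ccccc2C1=O | starting material
5 | benzyl 1,3-dioxoisoindolin-2-yl butanedioate | O=C(CCC(=O)OCc1ccccc1)ON1C(=O)c2ccccc2C1=O | intermediate
6 | stearic acid (octadecanoic acid) | CCCCCCCCCCCCCCCCCC(=O)O | starting material
7 | 1,3-dioxoisoindolin-2-yl octadecanoate | CCCCCCCCCCCCCCCCCC(=O)ON1C(=O)c2ccccc2C1=O | intermediate
8 | benzyl eicosanoate (eicosanoic acid phenylmethyl ester) | CCCCCCCCCCCCCCCCCCCC(=O)OCc1ccccc1 | target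

Total step count: 4
Longest linear sequence: 3 steps (steps 1, 2 and 4); step 3 is a one-step side branch that joins at step 4.

Steps most likely to fail

Step 4. Homo-coupling of each radical partner may outrun the cross-coupling. Alkyl groups may be lost by hydrogen abstraction from the solvent or by β-hydride elimination at nickel. The long-chain ester may precipitate from the electrolyte, and the anode may passivate. The fallback sets out from 7 and comes back to the route at 8. It forms the same C3–C4 bond by a visible-light reductive decarboxylative Giese addition instead of a radical–radical union. 7 would be irradiated with blue LEDs in CH2Cl2 at rt with commercial benzyl acrylate (C=CC(=O)OCc1ccccc1, 3 equiv), Hantzsch ester (1.5 equiv) and Ru(bpy)3Cl2·6H2O (1 mol%). Single-electron reduction of 7 releases the heptadecyl radical, which adds to the terminal CH2 of the acrylate. The resulting radical next to the ester takes a hydrogen atom from the Hantzsch ester and should give 8 directly. Only one radical precursor is present, so the statistical cross/homo problem disappears. Compounds 3 and 5 are not needed on this path, and it makes no compound that is absent from the list (entry F0).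

Step 2. The carbodiimide adduct of the acid may rearrange by acyl migration to an unreactive N-acylurea, and the activated ester may hydrolyse back to 3 during chromatography. The fallback sets out from 3 and comes back at 5. It replaces in-flask carbodiimide activation by a discrete acid chloride. 3 would be treated with oxalyl chloride and catalytic DMF in CH2Cl2 at 0 °C to rt to give benzyl 4-chloro-4-oxobutanoate F1, whose co-products are all gases. After evaporation, F1 would be acylated onto 4 with Et3N in CH2Cl2 at 0 °C. This should give 5 with only a water-soluble ammonium salt to wash out, so that crystallisation can replace chromatography.

Step 3. Activation may be slow because the fatty acid is only partly dissolved. The waxy activated ester may be lost by co-crystallising with the urea or by hydrolysis on silica. The fallback sets out from 6 and comes back at 7. 6 would be heated with SOCl2 and catalytic DMF in toluene at 70 °C to give octadecanoyl chloride F2, from which excess reagent is removed under vacuum. Reaction of F2 with 4 and Et3N in THF at 0 °C should give 7 free of urea, to be purified by recrystallisation alone.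

Further compounds
F0 | step 4 | none | none
F1 | step 2 | benzyl 4-chloro-4-oxobutanoate | O=C(Cl)CCC(=O)OCc1ccccc1
F2 | step 3 | octadecanoyl chloride (stearoyl chloride) | CCCCCCCCCCCCCCCCCC(=O)Cl
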